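The readings come from a simulation on assumed constants; noise was put on by code.

Friday's charge is about twice Saturday's, yet at 3.00 d X reads 16.1% in one and 16.2% in the other, so I reckon in fractions of the charge.

| flask | D | remark | time |
|---|---|---|---|
| Saturday's | 0.059 M | run made earlier |  |
| Monday's | 0.029 M | run made earlier |  |
| Friday's | 0.12 M | run made earlier |  |
| spring | 0.059 M | everything together in a closed stirred flask, run for 5.0 d | 5.0 d |
| dusk | 0.059 M | one stirred flow tank at steady state, fed with the mixture as stated, mean residence time 5.0 d |  |

- Saturday's (time / d: X / %, J / %): 0.625: 1.2, 0; 1.25: 2.2, 0.4; 1.67: 6.7, 2.0; 2.50: 13.6, 8.1; 3.00: 16.1, 13.1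
- Monday's (time / d: X / %, J / %): 0.333: 0, 0; 0.625: 0, 0.5; 1.04: 2.3, 0.1; 2.00: 8.5, 3.2; 4.00: 20.3, 27.5
- Friday's (time / d: X / %, J / %): 0.833: 0.6, 1.3; 1.67: 6.1, 2.5; 2.50: 14.1, 8.6; 3.00: 16.2, 13.1; 4.00: 20.4, 27.3

(each reading ± 0.5 percentage points)

- the set-up with the highest share of X in all that became X or J, at the outlet or at the end ("none" if the first two lie within 2 percentage points) (spring / dusk / none)
- share of X in all that became X or J, at the outlet or at the end, spring
- share of X in all that became X or J, at the outlet or at the end, dusk

- the stated concentrations are those of everything mixed, before any reaction; amounts are the same in each set-up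
- the earlier runs were read with a standard deviation of 0.5 percentage points
- the earlier runs were made in a closed, stirred flask

J lags X, so I take J as made from X. On Friday, from 2.50 d to 4.00 d, the J gained divided by the area under the X curve gives my reading of the loss constant of X:

k = 0.723 d⁻¹

I count n = 3.61 turns of X, the time in the vessel times k, the Damköhler number of this step. In dusk, J is made at k times X and washed out once per residence time, so J/X equals n:

dusk: share = 1/(1 + n) = 21.7%

For spring I bracket from Friday's last reading. Friday's share has fallen from 62.1% at 2.50 d to 42.8% at 4.00 d, which I take as the bound from above. If no new X came after 4.00 d, the old X would shrink through its remaining turns: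

from below: 20.8%

For an estimate inside the bracket, I let the day up to 5.0 d bring as much new X and J as Friday's day before it brought, 18.4%, and age it from the middle of that day:

spring: 34.4%

The forecast puts spring at 34%, inside the bracket, and dusk at 22%, and names spring: “narrower residence-time spread wins”.

Spring gives 32.0%, inside the bracket, and dusk 21.5%, so spring leads by 10 percentage points.

    L ⇌ E (K = 2.40, k = 6.09 × 10⁻⁶ s⁻¹)
    E → X (k = 1.04 × 10⁻⁴ s⁻¹)
    G → L (k = 1.78 × 10⁻⁵ s⁻¹)
    D ⇌ Q (K = 2.10, k = 9.05 × 10⁻⁶ s⁻¹)
    D ⇌ Z (K = 0.350, k = 5.51 × 10⁻⁶ s⁻¹)
    X → J (k = 8.47 × 10⁻⁶ s⁻¹)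
    Q → G (k = 4.32 × 10⁻⁵ s⁻¹)

For the order to turn, that lead would have to shrink below 2 points. Running spring on to 5.59 d adds 0.427 of a turn, and there its share has moved by 5 points, less than the lead. Left to 50.0 d, spring counts 36.1 turns, and its share is 0%.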